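**Retrosynthetic overview**
- The target is the ester of a (3E,4S)-4-hydroxy enol lactone with a (2Z)-γ-keto acid. Disconnect the ester C–O bond (Yamaguchi), keeping the acid's carbinol as a TBS ether until the last step.
- The keto acid is the hydrolytically opened Z enol lactone, so both halves come from the E and Z isomers of one 3-tetradecylidene butanolide.
- The exocyclic C5=CH2 of each enol lactone comes from a 5-iodomethyl group (from 5-CH2OTBS) by dehydroiodination.
- Key C–C bond: intermolecular aldol of the lithium enolate of 3,5-di-O-TBS-2-deoxy-D-ribono-1,4-lactone with tetradecanal, then E1cB dehydration (E expected as major; Z also by photoisomerisation).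
- Rings: the single γ-lactone, carrying the (S)-carbinol of both halves, is made first from 2-deoxy-D-ribose. No other ring is formed, and in the acyl half this ring is opened again.

Assumption: the SMILES is read as (3E,4S) in the lactone half and (2Z,1′S) in the acyl half; 2-deoxy-D-ribose and tetradecanal are bought. TBS = tert-butyldimethylsilyl.

**Step 1**
Reactants: 1 2-deoxy-D-ribose
Product: 2 2-deoxy-D-ribono-1,4-lactone [(4S,5R)-4-hydroxy-5-(hydroxymethyl)oxolan-2-one]
Conditions: Br2, H2O, rt, 5 d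
Reagents that add atoms: none
Why: Bromine-water oxidation of the aldose hemiacetal to the aldono-γ-lactone leaves sugar C3 and C4 untouched; they become lactone C4 (S) and C5 (R).

**Step 2**
Reactants: 2 2-deoxy-D-ribono-1,4-lactone
Product: 3 3,5-di-O-TBS-2-deoxy-D-ribono-1,4-lactone [(4S,5R)-4-(TBSO)-5-(TBSO-methyl)oxolan-2-one]
Conditions: TBSCl, imidazole, DMF, rt
Reagents that add atoms: tert-butyldimethylsilyl chloride, CC(C)(C)[Si](C)(C)Cl
Why: Corey silylation caps both hydroxyls as silyl ethers, which are poor β-leaving groups and so let the lactone enolate of step 3 survive.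

**Step 3**
Reactants: 3 3,5-di-O-TBS-2-deoxy-D-ribono-1,4-lactone; 4 tetradecanal
Product: 6 (3S,4S,5R)-4-(TBSO)-5-(TBSO-methyl)-3-(1-hydroxytetradecyl)oxolan-2-one (3,4-trans; both carbinol epimers), via lithium enolate 5 (not isolated)
Conditions: LiN(iPr)2, THF, −78 °C; then 4, −78 °C; AcOH quench at −78 °C
Reagents that add atoms: none
Why: Key step, an intermolecular lithium-enolate aldol addition (Zimmerman–Traxler, attack anti to the 4-OTBS group) that joins the C14 chain to the sugar lactone; the two new centres are erased in step 4 and need no control, and −78 °C holds back β-elimination of the silyloxy group.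

**Step 4**
Reactants: 6 the aldol adduct
Product: 8 (3E,4S,5R)-3-tetradecylidene-4-(TBSO)-5-(TBSO-methyl)oxolan-2-one, via mesylate 7 (not isolated)
Conditions: MsCl, Et3N, CH2Cl2, 0 °C; then DBU, 0 °C → rt
Reagents that add atoms: none
Why: Mesylation then E1cB elimination completes the aldol condensation, the enolate expelling mesylate rather than the far poorer ring silyloxy group; E isomer 8 is expected to predominate (chain turned away from the enolate oxygen), and the minor Z isomer 9 is separated on silica and kept because both geometries are needed.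

**Step 5**
Reactants: 8 (3E,4S,5R)-3-tetradecylidene-4-(TBSO)-5-(TBSO-methyl)oxolan-2-one
Product: 9 (3Z,4S,5R)-3-tetradecylidene-4-(TBSO)-5-(TBSO-methyl)oxolan-2-one
Conditions: hν (300 nm), acetone, Ar, rt; chromatography, recovered 8 recycled
Reagents that add atoms: none
Why: Acetone-sensitised triplet E/Z photoisomerisation of the α-alkylidene lactone gives a photostationary mixture from which 9 is separated; C4 and C5 are not involved and triplet conditions hold back photodeconjugation.

**Step 6**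
Reactants: 8 (3E,4S,5R)-3-tetradecylidene-4-(TBSO)-5-(TBSO-methyl)oxolan-2-one
Product: 10 (3E,4S,5R)-5-(hydroxymethyl)-3-tetradecylidene-4-(TBSO)oxolan-2-one
Conditions: HF·pyridine, pyridine, THF, 0 °C
Reagents that add atoms: none
Why: Selective desilylation, the unhindered primary TBS ether being cleaved much faster than the secondary one next to the alkylidene group.

**Step 7**
Reactants: 10 (3E,4S,5R)-5-(hydroxymethyl)-3-tetradecylidene-4-(TBSO)oxolan-2-one
Product: 11 (3E,4S,5S)-5-(iodomethyl)-3-tetradecylidene-4-(TBSO)oxolan-2-one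
Conditions: PPh3, I2, imidazole, THF, 0 °C → rt
Reagents that add atoms: iodine, [I][I]
Why: Garegg–Samuelsson (Appel-type) iodination replaces the primary hydroxyl by SN2 at CH2; the C5 descriptor changes to S only because CH2I outranks C4.

**Step 8**
Reactants: 11 (3E,4S,5S)-5-(iodomethyl)-3-tetradecylidene-4-(TBSO)oxolan-2-one
Product: 12 (3E,4S)-5-methylidene-3-tetradecylidene-4-(TBSO)oxolan-2-one
Conditions: DBU, THF, 50 °C
Reagents that add atoms: none
Why: E2 dehydroiodination (the standard iodolactone-to-enol-lactone elimination) removes H5 and iodide to give the exocyclic enol lactone, C5 becoming sp2 and the C4 (S) centre staying untouched.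

**Step 9**
Reactants: 12 (3E,4S)-5-methylidene-3-tetradecylidene-4-(TBSO)oxolan-2-one
Product: 13 (3E,4S)-4-hydroxy-5-methylidene-3-tetradecylideneoxolan-2-one
Conditions: HF·pyridine, THF, 0 °C → rt
Reagents that add atoms: none
Why: Fluoride-driven desilylation under mildly acidic, non-aqueous conditions frees the C4 hydroxyl without hydrolysing the enol lactone or moving either exocyclic double bond.

**Step 10**
Reactants: 9 (3Z,4S,5R)-3-tetradecylidene-4-(TBSO)-5-(TBSO-methyl)oxolan-2-one
Product: 14 (3Z,4S,5R)-5-(hydroxymethyl)-3-tetradecylidene-4-(TBSO)oxolan-2-one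
Conditions: HF·pyridine, pyridine, THF, 0 °C
Reagents that add atoms: none
Why: Selective desilylation of the primary TBS ether, as in step 6.

**Step 11**
Reactants: 14 (3Z,4S,5R)-5-(hydroxymethyl)-3-tetradecylidene-4-(TBSO)oxolan-2-one
Product: 15 (3Z,4S,5S)-5-(iodomethyl)-3-tetradecylidene-4-(TBSO)oxolan-2-one
Conditions: PPh3, I2, imidazole, THF, 0 °C → rt
Reagents that add atoms: iodine, [I][I]
Why: Garegg–Samuelsson iodination of the primary alcohol, as in step 7.

**Step 12**
Reactants: 15 (3Z,4S,5S)-5-(iodomethyl)-3-tetradecylidene-4-(TBSO)oxolan-2-one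
Product: 16 (3Z,4S)-5-methylidene-3-tetradecylidene-4-(TBSO)oxolan-2-one
Conditions: DBU, THF, 50 °C
Reagents that add atoms: none
Why: E2 dehydroiodination to the exocyclic enol lactone, as in step 8.

**Step 13**
Reactants: 16 (3Z,4S)-5-methylidene-3-tetradecylidene-4-(TBSO)oxolan-2-one
Product: 17 (2Z)-2-[(1S)-1-(TBSO)-2-oxopropyl]hexadec-2-enoic acid
Conditions: Me3SnOH, ClCH2CH2Cl, 40 °C; then cold 0.5 M HCl wash
Reagents that add atoms: trimethyltin hydroxide, C[Sn](C)(C)O
Why: Near-neutral acyl–oxygen cleavage of the reactive enol ester (trimethyltin hydroxide ester hydrolysis) opens the ring and the released enol tautomerises to the methyl ketone; with no strong base present the new α-silyloxy ketone centre (former C4, S) and the Z alkene are preserved.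

**Step 14**
Reactants: 17 (2Z)-2-[(1S)-1-(TBSO)-2-oxopropyl]hexadec-2-enoic acid; 13 (3E,4S)-4-hydroxy-5-methylidene-3-tetradecylideneoxolan-2-one
Product: 19 (3E,4S)-5-methylidene-2-oxo-3-tetradecylideneoxolan-4-yl (2Z)-2-[(1S)-1-(TBSO)-2-oxopropyl]hexadec-2-enoate, via mixed anhydride 18 (not isolated)
Conditions: 2,4,6-Cl3C6H2COCl, Et3N, toluene, rt; then 13, 4-(dimethylamino)pyridine (DMAP), toluene, rt
Reagents that add atoms: none
Why: Yamaguchi esterification, DMAP attacking the less hindered acyl group of the mixed anhydride and the acylpyridinium acylating the hindered secondary alcohol with retention at C4; this is the method of choice for angelate-type Z acids, and a short run at rt in toluene limits Z→E drift and ketone epimerisation.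

**Step 15**
Reactants: 19 the O-TBS ether of the target
Product: 20 target, (3E,4S)-5-methylidene-2-oxo-3-tetradecylideneoxolan-4-yl (2Z)-2-[(1S)-1-hydroxy-2-oxopropyl]hexadec-2-enoate
Conditions: HF·pyridine, THF, 0 °C → rt
Reagents that add atoms: none
Why: Desilylation by Si–F bond formation under acidic non-aqueous conditions unveils the α-hydroxy ketone without epimerising C1′ or opening the enol lactone, as already shown on the same ring system in step 9.

**Compound list**
1 | 2-deoxy-D-ribose (open-chain form, 3S,4R) | O=CC[C@H](O)[C@H](O)CO | starting material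
2 | 2-deoxy-D-ribono-1,4-lactone, (4S,5R)-4-hydroxy-5-(hydroxymethyl)oxolan-2-one | OC[C@H]1OC(=O)C[C@@H]1O | intermediate
3 | (4S,5R)-4-(TBSO)-5-(TBSO-methyl)oxolan-2-one | CC(C)(C)[Si](C)(C)OC[C@H]1OC(=O)C[C@@H]1O[Si](C)(C)C(C)(C)C | intermediate
4 | tetradecanal | CCCCCCCCCCCCCC=O | starting material
5 | lithium enolate of 3 | CC(C)(C)[Si](C)(C)OC[C@H]1OC(O[Li])=C[C@@H]1O[Si](C)(C)C(C)(C)C | intermediate
6 | (3S,4S,5R)-4-(TBSO)-5-(TBSO-methyl)-3-(1-hydroxytetradecyl)oxolan-2-one, epimers at the carbinol | CCCCCCCCCCCCCC(O)[C@@H]1C(=O)O[C@H](CO[Si](C)(C)C(C)(C)C)[C@H]1O[Si](C)(C)C(C)(C)C | intermediate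
7 | 1-[(3R,4S,5R)-4-(TBSO)-5-(TBSO-methyl)-2-oxooxolan-3-yl]tetradecyl methanesulfonate, epimers at the carbinol | CCCCCCCCCCCCCC(OS(C)(=O)=O)[C@@H]1C(=O)O[C@H](CO[Si](C)(C)C(C)(C)C)[C@H]1O[Si](C)(C)C(C)(C)C | intermediate
8 | (3E,4S,5R)-3-tetradecylidene-4-(TBSO)-5-(TBSO-methyl)oxolan-2-one | CCCCCCCCCCCCC/C=C1/C(=O)O[C@H](CO[Si](C)(C)C(C)(C)C)[C@H]1O[Si](C)(C)C(C)(C)C | intermediate
9 | (3Z,4S,5R)-3-tetradecylidene-4-(TBSO)-5-(TBSO-methyl)oxolan-2-one | CCCCCCCCCCCCC/C=C1\C(=O)O[C@H](CO[Si](C)(C)C(C)(C)C)[C@H]1O[Si](C)(C)C(C)(C)C | intermediate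
10 | (3E,4S,5R)-5-(hydroxymethyl)-3-tetradecylidene-4-(TBSO)oxolan-2-one | CCCCCCCCCCCCC/C=C1/C(=O)O[C@H](CO)[C@H]1O[Si](C)(C)C(C)(C)C | intermediate
11 | (3E,4S,5S)-5-(iodomethyl)-3-tetradecylidene-4-(TBSO)oxolan-2-one | CCCCCCCCCCCCC/C=C1/C(=O)O[C@H](CI)[C@H]1O[Si](C)(C)C(C)(C)C | intermediate
12 | (3E,4S)-5-methylidene-3-tetradecylidene-4-(TBSO)oxolan-2-one | C=C1OC(=O)/C(=C/CCCCCCCCCCCCC)[C@@H]1O[Si](C)(C)C(C)(C)C | intermediate
13 | (3E,4S)-4-hydroxy-5-methylidene-3-tetradecylideneoxolan-2-one | C=C1OC(=O)/C(=C/CCCCCCCCCCCCC)[C@@H]1O | intermediate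
14 | (3Z,4S,5R)-5-(hydroxymethyl)-3-tetradecylidene-4-(TBSO)oxolan-2-one | CCCCCCCCCCCCC/C=C1\C(=O)O[C@H](CO)[C@H]1O[Si](C)(C)C(C)(C)C | intermediate
15 | (3Z,4S,5S)-5-(iodomethyl)-3-tetradecylidene-4-(TBSO)oxolan-2-one | CCCCCCCCCCCCC/C=C1\C(=O)O[C@H](CI)[C@H]1O[Si](C)(C)C(C)(C)C | intermediate
16 | (3Z,4S)-5-methylidene-3-tetradecylidene-4-(TBSO)oxolan-2-one | C=C1OC(=O)/C(=C\CCCCCCCCCCCCC)[C@@H]1O[Si](C)(C)C(C)(C)C | intermediate
17 | (2Z)-2-[(1S)-1-(TBSO)-2-oxopropyl]hexadec-2-enoic acid | OC(=O)/C(=C\CCCCCCCCCCCCC)[C@H](O[Si](C)(C)C(C)(C)C)C(C)=O | intermediate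
18 | mixed anhydride of 17 with 2,4,6-trichlorobenzoic acid | O=C(OC(=O)/C(=C\CCCCCCCCCCCCC)[C@H](O[Si](C)(C)C(C)(C)C)C(C)=O)c1c(Cl)cc(Cl)cc1Cl | intermediate
19 | (3E,4S)-5-methylidene-2-oxo-3-tetradecylideneoxolan-4-yl (2Z)-2-[(1S)-1-(TBSO)-2-oxopropyl]hexadec-2-enoate | C=C1OC(=O)/C(=C/CCCCCCCCCCCCC)[C@@H]1OC(=O)/C(=C\CCCCCCCCCCCCC)[C@H](O[Si](C)(C)C(C)(C)C)C(C)=O | intermediate
20 | (3E,4S)-5-methylidene-2-oxo-3-tetradecylideneoxolan-4-yl (2Z)-2-[(1S)-1-hydroxy-2-oxopropyl]hexadec-2-enoate | C=C1OC(=O)/C(=C/CCCCCCCCCCCCC)[C@@H]1OC(=O)/C(=C\CCCCCCCCCCCCC)[C@H](O)C(C)=O | target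

**Totals**
Total step count: 15.
Longest linear sequence: 11 steps (steps 1, 2, 3, 4, 5, 10, 11, 12, 13, 14, 15).

**Three steps most likely to fail**

Step 14 (esterification). A hindered angelate-type Z acid must acylate a hindered, doubly allylic alcohol that carries a sensitive enol lactone; Z→E drift of the acid and epimerisation of the α-silyloxy ketone under DMAP/Et3N are the dangers. Fallback: make the ester bond before ring A carries its enol lactone, so that forcing acylation is tolerated. Setting out from 11, HF·pyridine removes the secondary TBS group to give (3E,4S,5S)-4-hydroxy-5-(iodomethyl)-3-tetradecylideneoxolan-2-one F8. F8 is acylated with 17 (Yamaguchi anhydride at 50 °C, or the acid fluoride of 17) to give (3E,4S,5S)-5-(iodomethyl)-2-oxo-3-tetradecylideneoxolan-4-yl (2Z)-2-[(1S)-1-(TBSO)-2-oxopropyl]hexadec-2-enoate F9. The exocyclic alkene is then formed last by neutral dehydroiodination with AgF in pyridine at rt, which returns to the route at 19.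

Step 5 (photoisomerisation). The photostationary state may be poor in Z, or deconjugation may compete; the E/Z ratio of step 4 is also a prediction. Whatever that ratio, step 4 delivers both isomers, and the irradiation can be run from either one. Fallback: build the Z-alkylidene lactone stereospecifically by a second aldol-type union.
- Setting out from 4, CBr4/PPh3 gives 1,1-dibromopentadec-1-ene F1.
- n-BuLi (2 equiv, THF, −78 °C) gives lithium pentadec-1-yn-1-ide F2, trapped with ClCO2Et as ethyl hexadec-2-ynoate F3.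
- cis-Hydroalumination with iBu2AlH and N-methylmorpholine N-oxide (THF, 0 °C) gives diisobutyl[(1E)-1-(ethoxycarbonyl)pentadec-1-en-1-yl]aluminium F4, with H and Al cis and the chain cis to the ester.
- F4 adds to bought (R)-2,3-O-isopropylideneglyceraldehyde under Felkin–Anh control to give ethyl (2Z)-2-[(S)-[(4R)-2,2-dimethyl-1,3-dioxolan-4-yl](hydroxy)methyl]hexadec-2-enoate F5; the syn diastereomer is removed on silica.
- Aqueous trifluoroacetic acid in THF removes the acetonide and closes the γ-lactone to (3Z,4S,5R)-4-hydroxy-5-(hydroxymethyl)-3-tetradecylideneoxolan-2-one F6. The anti adduct has the same erythro configuration as the 2-deoxy-D-ribo series, which also proves the assignment.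
- Bis-silylation of F6 (TBSOTf, 2,6-lutidine) returns to the route at 9.

Step 13 (ring opening to the keto acid). The product is a β,γ-unsaturated α-silyloxy ketone that can epimerise or isomerise if any basic species lingers, and the TBS group limits the use of aqueous acid. Fallback: avoid hydrolysis altogether. Setting out from 16, neutral alcoholysis with allyl alcohol catalysed by the distannoxane ClBu2SnOSnBu2Cl (toluene, 50 °C) gives prop-2-en-1-yl (2Z)-2-[(1S)-1-(TBSO)-2-oxopropyl]hexadec-2-enoate F7. Deallylation of F7 with Pd(PPh3)4 (zerovalent palladium) and PhSiH3 in CH2Cl2 at rt returns to the route at 17.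

**Further compounds**
F1 | step 5 | 1,1-dibromopentadec-1-ene | CCCCCCCCCCCCCC=C(Br)Br
F2 | step 5 | lithium pentadec-1-yn-1-ide | [Li]C#CCCCCCCCCCCCCC
F3 | step 5 | ethyl hexadec-2-ynoate | CCCCCCCCCCCCCC#CC(=O)OCC
F4 | step 5 | diisobutyl[(1E)-1-(ethoxycarbonyl)pentadec-1-en-1-yl]aluminium | CCCCCCCCCCCCC/C=C(\C(=O)OCC)[Al](CC(C)C)CC(C)C
F5 | step 5 | ethyl (2Z)-2-[(S)-[(4R)-2,2-dimethyl-1,3-dioxolan-4-yl](hydroxy)methyl]hexadec-2-enoate | CCCCCCCCCCCCC/C=C(\C(=O)OCC)[C@H](O)[C@H]1COC(C)(C)O1
F6 | step 5 | (3Z,4S,5R)-4-hydroxy-5-(hydroxymethyl)-3-tetradecylideneoxolan-2-one | CCCCCCCCCCCCC/C=C1\C(=O)O[C@H](CO)[C@H]1O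
F7 | step 13 | prop-2-en-1-yl (2Z)-2-[(1S)-1-(TBSO)-2-oxopropyl]hexadec-2-enoate | C=CCOC(=O)/C(=C\CCCCCCCCCCCCC)[C@H](O[Si](C)(C)C(C)(C)C)C(C)=O
F8 | step 14 | (3E,4S,5S)-4-hydroxy-5-(iodomethyl)-3-tetradecylideneoxolan-2-one | CCCCCCCCCCCCC/C=C1/C(=O)O[C@H](CI)[C@H]1O
F9 | step 14 | (3E,4S,5S)-5-(iodomethyl)-2-oxo-3-tetradecylideneoxolan-4-yl (2Z)-2-[(1S)-1-(TBSO)-2-oxopropyl]hexadec-2-enoate | CCCCCCCCCCCCC/C=C1/C(=O)O[C@H](CI)[C@H]1OC(=O)/C(=C\CCCCCCCCCCCCC)[C@H](O[Si](C)(C)C(C)(C)C)C(C)=O
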